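**Plan**

1. Numbering used throughout (longipinane): C1(=O)–C2=C3(CH3)–C4–C5–C6(CH3)2–C7(O)–C8–C9(O)–C10(CH3)–C11, with the further bonds C1–C11, C4–C10 and C5–C11.
2. Retrosynthetic cuts, in order: the two ester C–O bonds and C7–H (O-9 ester and C-7 carbinol arise together from a 9-hydroxy-7-ketone); C9–O (borylation/oxidation of a C8=C9 enone); C2–C3 (aldol condensation of acetyl groups on C4 and C11); then C5–C6 and C9–C10 together.
3. Enabling feature: C5 and C10 are the 1,3-carbons of the cyclobutane C4–C5–C11–C10 and are spanned by C6–C9 (a bicyclo[4.1.1]octane). Both bonds are therefore the ends of a four-carbon unit added across the central C5–C10 bond of a bicyclo[1.1.0]butane; C6 (α to the C7 ketone) is a radical donor and C9 (β-carbon of the C7 enone) a radical acceptor.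
4. Forward ring order: cyclopropene, then bicyclobutane (C4, C5, C10, C11 with both acetyl precursors), then the seven-membered ring by radical annulation, then the cyclohexenone by aldol condensation; oxygenation at C9 and C7 and the acylations follow.
5. Stereochemistry: all intermediates up to 12 are racemic or meso. The relative configuration of C4, C5, C10 and C11 is imposed by the two cis-1,3 bridges on opposite faces of the cyclobutane, and their absolute configuration by the chiral amine in step 7. C9 is set by the chiral copper catalyst in step 8, C7 by hydride delivery syn to O-9 in step 9, and the E-tigloyl geometry by the reagent.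

Key step: step 6

Assumption: in step 8 the catalyst enantiomer named is taken to give the drawn configuration; if the sense of induction is the opposite, (S,S)-QuinoxP* is used instead. Step 7 is written for the amine pseudo-enantiomer that gives the configuration drawn.

**Route**

Step 1
Reactants: 1 propyne; 2 ethyl diazoacetate
Product: 3 ethyl 2-methylcycloprop-2-ene-1-carboxylate (racemic)
Conditions: Rh2(OAc)4 (0.5 mol%), excess 1, CH2Cl2, 0 °C to rt, slow addition of 2
Reagents that add atoms: ethyl diazoacetate (2), [N-]=[N+]=CC(=O)OCC
Why: Carbenoid [2+1] cyclopropenation of a terminal alkyne, a standard reaction of diazoacetates; the single stereocentre is racemic and is absorbed into a meso compound in step 2.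

Step 2
Reactants: 3 ethyl 2-methylcycloprop-2-ene-1-carboxylate; 2 ethyl diazoacetate
Product: 4 diethyl (exo,exo)-1-methylbicyclo[1.1.0]butane-2,4-dicarboxylate (meso)
Conditions: [Cu(MeCN)4]PF6 (5 mol%), CH2Cl2, rt, syringe-pump addition of 2; chromatography to remove the exo,endo isomer
Reagents that add atoms: ethyl diazoacetate (2), [N-]=[N+]=CC(=O)OCC
Why: Carbenoid cyclopropanation of the strained cyclopropene double bond (classical double carbene addition to an alkyne); the carbenoid should approach anti to the ring ester, which becomes exo, and the incoming ester should prefer the less hindered exo position.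

Step 3
Reactants: 4 diethyl (exo,exo)-1-methylbicyclo[1.1.0]butane-2,4-dicarboxylate; 5 N,O-dimethylhydroxylamine hydrochloride
Product: 6 (exo,exo)-N,N'-dimethoxy-N,N',1-trimethylbicyclo[1.1.0]butane-2,4-dicarboxamide (meso)
Conditions: 5, iPrMgCl, THF, −20 to 0 °C
Reagents that add atoms: N,O-dimethylhydroxylamine hydrochloride (5), CNOC.Cl
Why: Weinreb amidation of both esters by the chloromagnesium amide made in situ; the bicyclobutane offers no competing acidic or electrophilic site and the wing stereocentres are untouched.

Step 4
Reactants: 6 the bis-Weinreb amide; 7 methylmagnesium bromide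
Product: 8 (exo,exo)-2,4-diacetyl-1-methylbicyclo[1.1.0]butane (meso)
Conditions: MeMgBr, THF, −78 to 0 °C; aq NH4Cl
Reagents that add atoms: methylmagnesium bromide (7), C[Mg]Br
Why: Weinreb ketone synthesis; the chelated tetrahedral adducts prevent over-addition and collapse on work-up to the bis(methyl ketone) with retention of the exo,exo configuration.

Step 5
Reactants: 9 2-bromo-2-methylpropanoyl bromide; 10 (E)-1,2-bis(tributylstannyl)ethene
Product: 11 (E)-4-bromo-4-methyl-1-(tributylstannyl)pent-1-en-3-one
Conditions: AlCl3, CH2Cl2, −78 to 0 °C
Reagents that add atoms: none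
Why: Friedel–Crafts-type ipso-acylation (acyldestannylation) of the vinylstannane with retention of the E geometry; it should stop after one acylation because the product enone is deactivated.

Step 6
Reactants: 8 (exo,exo)-2,4-diacetyl-1-methylbicyclo[1.1.0]butane; 11 (E)-4-bromo-4-methyl-1-(tributylstannyl)pent-1-en-3-one
Product: 12 7,8-diacetyl-1,5,5-trimethylbicyclo[4.1.1]oct-2-en-4-one (meso; both acetyl groups anti to the four-carbon bridge, cis to each other and to the 1-methyl)
Conditions: (Bu3Sn)2 (10 mol%), hν (sunlamp), degassed PhH (0.02 M), 30 °C, no hydrogen donor; filtration through neutral alumina, used at once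
Reagents that add atoms: none
Why: Proposed new method: Bu3Sn• from the ditin abstracts bromine from 11; the electrophilic tertiary α-keto radical adds to the strained, electron-rich central bond of 8 at the unsubstituted bridgehead (C-5), and the resulting nucleophilic tertiary cyclobutyl radical at the methyl-bearing carbon (C-10) closes onto the β-carbon of the tethered β-stannyl enone and expels Bu3Sn•, which carries the chain. The closest known reactions are Kharasch-type atom-transfer additions of halocarbon radicals across bicyclobutane central bonds and radical vinylation by addition–fragmentation of β-stannyl enones. The C5–C6 bond forms intermolecularly and the C9–C10 bond by a 7-endo-trig radical cyclisation, which completes the bicyclo[4.1.1]octenone. C-5 and C-10 become stereocentres: the tether forces the two new bonds to be cis-1,3 on the cyclobutane, and since the first radical should enter along the axis of the central bond, the bridge lies on the former concave face and the exo acetyls end up anti to it (a syn acetyl would in any case be epimerisable in step 7). The step needs attack at the unsubstituted bridgehead (giving the tertiary radical), 7-endo rather than 6-exo closure, and cascade rather than oligomerisation; these are secured by the methyl block at C-10, by polarity alternation (electrophilic radical with σ-bond, nucleophilic radical with enone β-carbon), by high dilution and by the absence of a hydrogen donor.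

Step 7
Reactants: 12 7,8-diacetyl-1,5,5-trimethylbicyclo[4.1.1]oct-2-en-4-one
Product: 14 longipina-2,8-diene-1,7-dione (C4, C5, C10, C11 as in the target), via ketol 13 (not isolated)
Conditions: 9-amino(9-deoxy)epiquinidine or 9-amino(9-deoxy)epiquinine (20 mol%; the pseudo-enantiomer that gives 14), AcOH (40 mol%), toluene, 4 Å MS, 0 °C to rt
Reagents that add atoms: none
Why: Primary-amine (enamine) catalysed intramolecular aldol condensation of a prochiral 1,5-diketone (6-enolendo aldol, then dehydration), a known desymmetrisation of 2,6-heptanediones; the catalyst chooses which enantiotopic acetyl acts as enamine donor (it becomes C1/C2) and so fixes the absolute configuration of C4, C5, C10 and C11, and closure should be helped by relief of the transannular repulsion between the two 1,3-diaxial acetyls.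

Step 8
Reactants: 14 longipina-2,8-diene-1,7-dione; 15 bis(pinacolato)diboron
Product: 17 9-hydroxylongipin-2-ene-1,7-dione (hydroxyl on the face of the seven-membered ring turned toward C-11), via boryl ketone 16 (not isolated)
Conditions: CuCl (5 mol%), NaOtBu (10 mol%), (R,R)-QuinoxP* (6 mol%), 15 (1.1 equiv), MeOH (2 equiv), THF, 0 °C; then NaBO3·4H2O, THF/H2O, rt
Reagents that add atoms: NaBO3·4H2O (oxygen at C-9), [Na+].[Na+].O[B-]1(O)OO[B-](O)(O)OO1; bis(pinacolato)diboron (15; boron of 16 only), CC1(C)OB(OC1(C)C)B1OC(C)(C)C(C)(C)O1
Why: Enantioselective copper-boryl conjugate addition to a cyclic enone followed by stereoretentive C–B oxidation (known sequence); the β-monosubstituted cycloheptenone should react before the β,β-disubstituted cyclohexenone, and because the two faces of C8=C9 differ only through the remote enone bridge, the chiral bisphosphine–copper boryl complex decides the configuration at C-9.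

Step 9
Reactants: 17 9-hydroxylongipin-2-ene-1,7-dione; 18 3-methylbut-2-enal
Product: 19 7-hydroxy-1-oxolongipin-2-en-9-yl 3-methylbut-2-enoate (7-OH trans to the 9-ester, toward C-4)
Conditions: SmI2 (20 mol%, premixed with 18), 18 (6 equiv), THF, −10 °C
Reagents that add atoms: 3-methylbut-2-enal (18), CC(C)=CC=O
Why: Evans–Tishchenko reduction: the samarium-bound hemiacetal formed from the C-9 hydroxyl and the aldehyde delivers hydride through a six-membered transition state to the same face of the C-7 ketone, giving the 1,3-anti (trans) C-7 alcohol and placing the 3-methylbut-2-enoyl group on O-9, while the C-1 enone, which has no β-hydroxyl, is not reduced.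

Step 10
Reactants: 19 7-hydroxy-1-oxolongipin-2-en-9-yl 3-methylbut-2-enoate; 20 (E)-2-methylbut-2-enoyl chloride
Product: 21 1-oxo-7-[(E)-2-methylbut-2-enoyloxy]longipin-2-en-9-yl 3-methylbut-2-enoate (target)
Conditions: 20, DMAP (cat.), Et3N, CH2Cl2, 0 to 40 °C
Reagents that add atoms: (E)-2-methylbut-2-enoyl chloride (20), C/C=C(\C)C(Cl)=O
Why: DMAP-catalysed acylation of the hindered secondary alcohol; no stereocentre is touched and the E geometry comes from the reagent.

**Compound list**

1 | propyne | CC#C | starting material
2 | ethyl diazoacetate | [N-]=[N+]=CC(=O)OCC | starting material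
3 | ethyl 2-methylcycloprop-2-ene-1-carboxylate (racemic) | CCOC(=O)C1C=C1C | intermediate
4 | diethyl (exo,exo)-1-methylbicyclo[1.1.0]butane-2,4-dicarboxylate (meso) | C[C@@]12[C@@H](C(=O)OCC)[C@@H]1[C@H]2C(=O)OCC | intermediate
5 | N,O-dimethylhydroxylamine hydrochloride | CNOC.Cl | starting material
6 | (exo,exo)-N,N'-dimethoxy-N,N',1-trimethylbicyclo[1.1.0]butane-2,4-dicarboxamide (meso) | C[C@@]12[C@@H](C(=O)N(C)OC)[C@@H]1[C@H]2C(=O)N(C)OC | intermediate
7 | methylmagnesium bromide | C[Mg]Br | starting material
8 | (exo,exo)-2,4-diacetyl-1-methylbicyclo[1.1.0]butane (meso) | C[C@@]12[C@@H](C(C)=O)[C@@H]1[C@H]2C(C)=O | intermediate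
9 | 2-bromo-2-methylpropanoyl bromide | CC(C)(Br)C(Br)=O | starting material
10 | (E)-1,2-bis(tributylstannyl)ethene | CCCC[Sn](CCCC)(CCCC)/C=C/[Sn](CCCC)(CCCC)CCCC | starting material
11 | (E)-4-bromo-4-methyl-1-(tributylstannyl)pent-1-en-3-one | CC(C)(Br)C(=O)/C=C/[Sn](CCCC)(CCCC)CCCC | intermediate
12 | 7,8-diacetyl-1,5,5-trimethylbicyclo[4.1.1]oct-2-en-4-one (meso, acetyls anti to the four-carbon bridge) | O=C1C=C[C@@]2(C)[C@H](C(C)=O)[C@H]([C@@H]2C(C)=O)C1(C)C | intermediate
13 | 3-hydroxylongipin-8-ene-1,7-dione (aldol ketol, either C-3 epimer) | O=C1C=C[C@@]2(C)[C@@H]3C(=O)CC(C)(O)[C@H]2[C@@H]3C1(C)C | intermediate (not isolated)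
14 | longipina-2,8-diene-1,7-dione | O=C1C=C[C@@]2(C)[C@@H]3C(=O)C=C(C)[C@H]2[C@@H]3C1(C)C | intermediate
15 | bis(pinacolato)diboron | CC1(C)OB(OC1(C)C)B1OC(C)(C)C(C)(C)O1 | starting material
16 | 9-(4,4,5,5-tetramethyl-1,3,2-dioxaborolan-2-yl)longipin-2-ene-1,7-dione (boron toward C-11) | O=C1C[C@@H](B2OC(C)(C)C(C)(C)O2)[C@@]2(C)[C@@H]3C(=O)C=C(C)[C@H]2[C@@H]3C1(C)C | intermediate (not isolated)
17 | 9-hydroxylongipin-2-ene-1,7-dione (hydroxyl toward C-11) | O=C1C[C@@H](O)[C@@]2(C)[C@@H]3C(=O)C=C(C)[C@H]2[C@@H]3C1(C)C | intermediate
18 | 3-methylbut-2-enal | CC(C)=CC=O | starting material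
19 | 7-hydroxy-1-oxolongipin-2-en-9-yl 3-methylbut-2-enoate (7-OH trans to the 9-ester) | O[C@@H]1C[C@@H](OC(=O)C=C(C)C)[C@@]2(C)[C@@H]3C(=O)C=C(C)[C@H]2[C@@H]3C1(C)C | intermediate
20 | (E)-2-methylbut-2-enoyl chloride | C/C=C(\C)C(Cl)=O | starting material
21 | 1-oxo-7-[(E)-2-methylbut-2-enoyloxy]longipin-2-en-9-yl 3-methylbut-2-enoate | C/C=C(\C)C(=O)O[C@@H]1C[C@@H](OC(=O)C=C(C)C)[C@@]2(C)[C@@H]3C(=O)C=C(C)[C@H]2[C@@H]3C1(C)C | target

**Step count and risks**

Total step count: 10. Longest linear sequence: 9 (steps 1–4 and 6–10; step 5 is a one-step side branch).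

Steps most likely to fail:

Step 6. The stannyl-radical chain may not be sustained: the chain carrier may be lost by addition to the strained bond, or the cyclobutyl radical may be intercepted before the seven-membered ring closes. The fallback uses known reaction types in a tin-free redox chain; it sets out from 8 and 9 and returns at 12. Compound 9 is used to acylate tributyl(vinyl)stannane (AlCl3, CH2Cl2) to give 4-bromo-4-methylpent-1-en-3-one F1. CuBr/tris(2-pyridylmethyl)amine with ascorbic acid in MeCN then effects a Kharasch-type bromine atom-transfer addition of F1 across the central bond of 8, followed by atom-transfer 7-endo cyclisation onto the vinyl ketone; the copper halide keeps the radical concentration low and caps the final α-keto radical with bromine to give 3-bromo-7,8-diacetyl-1,5,5-trimethylbicyclo[4.1.1]octan-4-one F2. Dehydrobromination (Li2CO3, LiBr, DMF, 100 °C) then restores the enone of 12.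

Step 2. Carbenoid dimerisation and metal-induced ring opening of the cyclopropene may outrun cyclopropanation, and exo/endo control may be poor. The fallback sets out from 3 (with 2) and returns at 4. Uncatalysed 1,3-dipolar cycloaddition of 2 to the strained double bond of 3 (Et2O, rt, dark) gives diethyl 1-methyl-2,3-diazabicyclo[3.1.0]hex-2-ene-4,6-dicarboxylate F3 (either regioisomer serves). Immediate photolysis (350 nm, pentane, −20 °C) extrudes nitrogen and closes the second three-membered ring to 4.

Step 7. Discrimination between the two enantiotopic acetyl groups may be poor, or an uncatalysed racemic background condensation may compete. The fallback moves the source of absolute configuration to step 8; it sets out from 12 and returns at 17. Achiral condensation (pyrrolidine, AcOH, toluene) gives racemic bis-enone, that is 14 together with its mirror image ent-longipina-2,8-diene-1,7-dione F4. The chiral copper catalyst of step 8, whose facial preference at C-9 does not depend on the remote core, then converts 14 into 17 and F4 into the diastereomeric 9-hydroxy ketone F5 (hydroxyl toward C-4). Chromatography removes F5, and enantiopure 17 continues, at the cost of at most half of the material.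

Further compounds
F1 | step 6 | 4-bromo-4-methylpent-1-en-3-one | CC(C)(Br)C(=O)C=C
F2 | step 6 | 3-bromo-7,8-diacetyl-1,5,5-trimethylbicyclo[4.1.1]octan-4-one (racemic at C-3, acetyls anti to the bridge) | O=C1C(Br)C[C@@]2(C)[C@H](C(C)=O)[C@H]([C@@H]2C(C)=O)C1(C)C
F3 | step 2 | diethyl 1-methyl-2,3-diazabicyclo[3.1.0]hex-2-ene-4,6-dicarboxylate | CCOC(=O)C1N=NC2(C)C(C(=O)OCC)C12
F4 | step 7 | ent-longipina-2,8-diene-1,7-dione | O=C1C=C[C@]2(C)[C@H]3C(=O)C=C(C)[C@@H]2[C@H]3C1(C)C
F5 | step 7 | 9-hydroxy-ent-longipin-2-ene-1,7-dione with the hydroxyl toward C-4 (diastereomer of 17) | O=C1C[C@@H](O)[C@]2(C)[C@H]3C(=O)C=C(C)[C@@H]2[C@H]3C1(C)C
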